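The runs were generated by integration from invented constants; the scatter is artificial.

The easy mistake with this flask is to scale its rate by the whole charge of free catalyst, as if the added ligand took none of it.

in all of them: substrate 0.51 M; gas 50 mM (held); added ligand 0.13 mM
- noon: scavenger 0.30 equiv; free catalyst 0.07 mol%; run made earlier
- dusk: scavenger 0.30 equiv; free catalyst 0.11 mol%; run made earlier
- flask: scavenger 0.300 equiv; free catalyst 0.05 mol%; time 15 min

| run | time / min | substrate / % | product / % |
|---|---|---|---|
| noon | 1.33 | 96.7 | 3.0 |
| noon | 4.00 | 90.6 | 9.6 |
| noon | 6.00 | 85.3 | 14.7 |
| noon | 10.0 | 75.3 | 24.7 |
| noon | 15.0 | 63.7 | 37.0 |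
| noon | 20.0 | 51.3 | 48.4 |
| dusk | 3.00 | 87.0 | 12.7 |
| dusk | 6.00 | 74.6 | 25.2 |
| dusk | 10.0 | 57.4 | 41.9 |
| dusk | 12.0 | 49.7 | 49.8 |
| dusk | 15.0 | 37.7 | 62.7 |
| dusk | 20.0 | 18.4 | 81.5 |

(scatter of a reading: 0.3 percentage points)

- part of the substrate that has reacted at 15 min
- share of the unused coupling partner that is free and not bound as idle adduct, at 15 min

- what is said of released group includes idle adduct
- at the start none of coupling partner is dissolved
- the earlier runs were read with a standard deviation of 0.3 percentage points
- reactions considered so far: catalyst intermediate B -> released group + catalyst intermediate C; coupling partner + released group <-> idle adduct; catalyst intermediate A -> catalyst intermediate B; catalyst intermediate E -> free catalyst + product; catalyst intermediate D -> catalyst intermediate E; gas <-> coupling partner; scavenger + released group -> scavenged by-product; free catalyst + added ligand <-> idle complex; coupling partner + free catalyst -> catalyst intermediate A; substrate + catalyst intermediate C <-> catalyst intermediate D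
- the earlier runs do not show how much of coupling partner is bound; that part of a forecast is a guess

We read the two runs against each other. In the noon run, product goes from 24.7% at 10.0 min to 48.4% at 20.0 min, about twice the amount in twice the time, so the reaction is nearly zero order in substrate. The last rows then give a steady rate, as a fraction of the substrate charged: 0.0242 /min at noon and 0.0408 /min at dusk.

That rate ratio, 1.69, is larger than the loading ratio, 1.57. Plain scaling therefore gives this flask 25.9% from noon but 27.8% from dusk.

So we take the pairing of free catalyst with added ligand as fast and assume it removes a fixed part of each charge. A straight line through both runs gives 41.4 /min per unit of working catalyst. It also gives the held loading, the part of the loading, counted like the loading against the substrate charged, that does no work on this line, as 0.0115%. This is less than the ligand's own charge of 0.0255%.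

By this reckoning of ours, this flask keeps 0.0385% working and runs at 0.0159 /min, which gives us 23.9% at 15 min. The readings show no bound partner, so we give no share.

The forecast says 24.8%, above ours, holding that "the ligand removes some catalyst". It puts the free share at 75% and calls that a guess.

The flask gives 24.1% reacted and 89.0% free.

    catalyst intermediate B → released group + catalyst intermediate C (k = 2.50 /s)
    coupling partner + released group ⇌ idle adduct, settled at all times (K = 7.00 /M)
    catalyst intermediate A → catalyst intermediate B (k = 300 /s)
    catalyst intermediate E → free catalyst + product (k = 2.40 /s)
    catalyst intermediate D → catalyst intermediate E (k = 3.20 /s)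
    gas ⇌ coupling partner, rate k6*(csat - [coupling partner]) (kL = 0.310 /s)
    scavenger + released group → scavenged by-product (k = 0.110 /M/s)
    free catalyst + added ligand ⇌ idle complex, settled at all times (K = 3.60 × 10⁵ /M)
    coupling partner + free catalyst → catalyst intermediate A (k = 530 /M/s)
    substrate + catalyst intermediate C ⇌ catalyst intermediate D (K = 9.90 /M, k = 480 /M/s)

At 15 min this flask holds 0.00611 M of idle adduct beside 0.0495 M of coupling partner, and its free share stands above the forecast's. Now take the same flask with 0.2 mol% of free catalyst. With the held loading taken off, our straight line for it reaches the end of the substrate at 12.8 min, earlier than 15 min, and that flask has 99.9% reacted at 15 min.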